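# Proposed synthesis of (1R,3aR,4R,5S,7aS)-5-ethyl-1,3,4,7-tetramethyl-5-[(1E,3E)-4-phenylbuta-1,3-dienyl]-3a,4,5,7a-tetrahydro-1H-indene-4-carboxylic acid (22)

Remark on the chemistry: the target is read as the (1R,3aR,4R,5S,7aS) acid with a trans ring fusion; the carbocycle keeps the target's indene locants (C1–C3, C3a, C4–C7, C7a) in every intermediate, the side-chain carbon on C5 is C1', and the face of the six-membered ring carrying the C4 methyl and C5 ethyl groups is called the alkyl face, the opposite one the lactone face.

## The problem

Compound 22 is a tetrahydroindene: a cyclohexene (C3a, C4–C7, C7a) trans-fused to a cyclopentene (C1–C3, C3a, C7a), with five contiguous stereocentres (C1, C7a, C3a, C4, C5). C4 (methyl, carboxyl) and C5 (ethyl, phenylbutadienyl) are adjacent quaternary carbons. Making this pair with absolute control is the central difficulty, and once made it is the only handle for setting C3a, which in turn directs C7a and C1. The trans fusion puts the C3a–C3 bond on the alkyl face and the C7a–C1 bond on the lactone face. A trans-fused cyclopentene is strained, so this relationship cannot be expected from equilibration after ring closure and has to be built as a trans-2,3-disubstituted cyclohexanone first. The phenylbutadiene is sensitive to acid, light and electrophiles, both ring alkenes are trisubstituted and migrate under protic acid, and a carboxyl group on a quaternary carbon is hard to free from a simple ester; the diene should therefore come last and the acid should travel in a form that opens under mild conditions. The enabling feature is that the carboxyl on C4 and C1' on C5 are cis: with C1' at the aldehyde level they close to a cis-fused γ-lactone acetal, the retron of a 5-alkoxybutenolide whose C=C carries ethyl on the β carbon and methyl on the α carbon. The other four ring carbons, C6–C7–C7a–C3a with oxygen wanted at C7, are those of a 1-alkoxy-3-silyloxybutadiene, so the six-membered ring can be closed across C5–C6 and C4–C3a by a (4+2) cycloaddition that creates both quaternary centres at once.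

## Retrosynthesis

**Side chain (22 ⇒ 19 + 20).** The C1'=C2' bond is cut. The diene is the most fragile part and is made last. This cut leaves a non-enolisable aldehyde on C5, already present at the right oxidation level in hydroxy lactone 19, and a commercial cinnamyl phosphonate 20. A cut at C2'–C3' (cross-coupling) would need a vinyl halide and an ester protecting group and is kept in reserve. The forward Horner–Wadsworth–Emmons reaction must be E-selective and must tolerate the neighbouring carboxylate.

**Acid and aldehyde from one acetal (19 ⇒ 18).** The lactol is traced to menthyl pseudo-ester 18, in which one acetal masks both the aldehyde and the acid and carries the auxiliary. No separate ester is then needed, which avoids a hydrolysis at a quaternary carbon. The release must avoid hot acid because of the two trisubstituted alkenes.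

**C7 methyl (18 ⇒ 17 ⇒ 15).** The C7–CH3 bond is cut back to enol triflate 17 and ketone 15. Methyl addition to the ketone followed by dehydration would not control the position of the alkene; the enol triflate fixes it at C6=C7. The forward step needs kinetic enolisation toward the C6 methylene and not toward the ring-fusion methine.

**Cyclopentene (15 ⇒ 14).** The C2=C3 bond is cut by ring-closing metathesis to diene 14. Closing the five-membered ring by alkylation, aldol or Michael addition at C7a or C3a would give the cis-fused bicycle; metathesis forms a bond remote from the stereocentres and simply joins two groups that are already trans. Ketone 14 is a monocarbocyclic trans-2,3-disubstituted cyclohexanone, the arrangement that is thermodynamically preferred at the epimerisable C7a.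

**Ring-fusion substituents (14 ⇒ 12 ⇒ 10 ⇒ 8).** Three bonds are cut in turn: C1–vinyl (conjugate addition to ethylidene ketone 12), C7a=C1 (aldol condensation, via 10) and C3a–C3 (conjugate addition of isopropenyl to enone 8). Direct alkylation of the enolate with a but-3-en-2-yl electrophile would control neither regiochemistry (linear versus branched) nor C1. The aldol/elimination/second addition sequence builds the branched chain with classical reactions and sets C1 by allylic strain. Enone 8 retains only the two quaternary centres and the acetal. The forward steps need addition to C3a from the alkyl face and addition to C1 anti to the C3a substituent.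

**Six-membered ring and quaternary pair (8 ⇒ 5 + 6).** C5–C6 and C4–C3a are cut. The C6=C7 alkene of the target suggests the other pair (C4–C5 and C3a–C7a), but that would ask a cycloaddition to form the bond between the two quaternary carbons. The chosen cut keeps C4 and C5 joined as the ring-locked alkene of butenolide 5 and makes the remaining four carbons the commercial diene 6. Complexity falls from three stereocentres and two rings to one acetal stereocentre. The forward reaction needs attack anti to the menthyloxy group, the polarity-matched regiochemistry, and enough driving force to engage a tetrasubstituted dienophile.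

**Dienophile (5 ⇒ 4 ⇒ 3 ⇒ 1 + 2).** The C3–CH3 and C4–ethyl bonds are cut by two cross-couplings on dibromide 3, which comes from mucobromic acid 1 and (−)-menthol 2. A one-step condensation of butanal with pyruvic acid to the hydroxybutenolide would be shorter but is not relied on, because pyruvic acid tends to react with aldehydes through its own enol. In 3 the order of reactivity of the two C–Br bonds (C4 first) fixes which carbon receives ethyl and which methyl.

## Roads not taken

Alternative 1: The cut removes the ring-fusion bond C3a–C7a and both bonds to a ketone carbon placed at C2. A rhodium-catalysed carbonylative enyne cyclisation (Pauson–Khand type) would join an alkyne on C4, a propenyl group on C7 and carbon monoxide, closing the cyclohexene and a cyclopentenone in one step to give A1.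
- Merit: ring economy. Both carbocycles and the ring-fusion bond arise at once, where the chosen plan spends four steps (5 to 8) on the five-membered ring.
- Weak points: both quaternary carbons must already be present and must be made with absolute control on an open chain, where no ring locks the substituents. The alkene partner is part of a conjugated diene, so chemoselectivity and the configurations at C1 and C7a are not assured. A1 also has the wrong oxidation pattern: the C2 ketone must be removed and the C3=C3a alkene moved to C2=C3 with hydrogen delivered to C3a on the correct face, and the trans fusion would depend on that late transfer.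
- Comparison: against the better ring economy of this road, the chosen plan offers a one-step, auxiliary-controlled construction of the C4/C5 pair and a ring fusion assembled from a trans-disubstituted ketone.

Alternative 2: The cyclopentene is cut at C2=C3 and C1–C2. An acetyl group on C3a would be turned into an alkylidene carbene with a lithiated silyldiazomethane reagent, and 1,5-insertion into a methylene C–H bond of an ethyl group on C7a would form the trisubstituted alkene and the C1–C2 bond together, giving tricyclic lactone A2.
- Merit: for the five-membered ring this is the shorter road; it needs no alkene partner at C1 and no metathesis.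
- Weak points: the two methylene hydrogens are diastereotopic, so C1 rests on a selectivity the substrate does not clearly dictate. The insertion must close a strained trans-fused ring in competition with other C–H bonds within reach and with 1,2-shift to an alkyne. The γ-lactone of A2 holds C1' at the alcohol level, so ring opening and oxidation must precede the olefination.
- Comparison: the six-membered ring with its quaternary pair still has to be made, most plausibly by the same cycloaddition, so this road differs only in the annulation. The chosen plan accepts three more steps there in exchange for a C1 centre set by a conformationally reasoned conjugate addition, with a catalyst-controlled reserve.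

Alternative 3: The cut is the C4–C5 bond itself, made by an Ireland–Claisen ring contraction. With the future carboxyl carbon held as an ester on C7, and C7 carrying a trisubstituted E-alkenyl group (C6=C5), enolisation and O-silylation would trigger a [3,3] shift that forms C4–C5, breaks C7–O and closes the cyclohexene, giving acid A3 with a protected hydroxymethyl group in place of the diene.
- Merits: in three respects this is the stronger design. The most congested bond forms intramolecularly by a sigmatropic shift that tolerates fully substituted termini, the C6=C7 alkene appears in the right place without any enolisation problem, and the rearrangement itself frees the carboxylic acid.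
- Weak points: the cost falls before the key step. The rearrangement substrate must already hold the cyclopentene with C1, C3a and C7a set, a tertiary allylic ester linkage inside a six-membered lactone and a stereodefined trisubstituted alkene. The configuration at both quaternary carbons depends on chair-versus-boat selection in a bicyclic transition state that is hard to predict.
- Comparison: the chosen plan reaches its key-step substrate in three steps from bulk chemicals and fixes C4/C5 by a mechanism without that ambiguity, but it must accept a kinetic enol triflate formation (step 9) and a late unmasking of the acid (step 11).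

Key step: step 4

## Route

Step 1
Reactants: 1 mucobromic acid (3,4-dibromo-5-hydroxyfuran-2(5H)-one); 2 (−)-menthol ((1R,2S,5R)-2-isopropyl-5-methylcyclohexan-1-ol)
Product: 3 (5S)-3,4-dibromo-5-[(1R,2S,5R)-menthyloxy]furan-2(5H)-one
Conditions: H2SO4 (cat.), toluene, reflux (Dean–Stark); crystallisation of the (5S) epimer
Reagents that add atoms: none
Why: Acid-catalysed acetalisation of the cyclic hemiacetal (pseudo-ester formation) with azeotropic removal of water, a standard reaction of mucohalic acids; the acetal carbon forms as both epimers, the (5S) epimer is to be separated by fractional crystallisation (chromatography if needed) and the (5R) epimer re-equilibrated with acid and recycled.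

Step 2
Reactants: 3 (5S)-3,4-dibromo-5-[(1R,2S,5R)-menthyloxy]furan-2(5H)-one
Product: 4 (5S)-3-bromo-4-ethyl-5-[(1R,2S,5R)-menthyloxy]furan-2(5H)-one
Conditions: EtB(OH)2, PdCl2(MeCN)2 (5 mol%), AsPh3, Ag2O, THF, 65 °C
Reagents that add atoms: ethylboronic acid, CCB(O)O
Why: Suzuki–Miyaura coupling; oxidative addition should occur at the C4–Br bond (the vinylogous acyl bromide) well before the α C3–Br bond, so ethyl enters at C4 only, and the base-free Ag2O conditions leave the acetal centre untouched.

Step 3
Reactants: 4 (5S)-3-bromo-4-ethyl-5-[(1R,2S,5R)-menthyloxy]furan-2(5H)-one
Product: 5 (5S)-4-ethyl-3-methyl-5-[(1R,2S,5R)-menthyloxy]furan-2(5H)-one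
Conditions: SnMe4, PdCl2(PPh3)2 (5 mol%), CuI (cat.), NMP, 90 °C
Reagents that add atoms: tetramethyltin, C[Sn](C)(C)C
Why: Stille coupling of the remaining α-bromide under neutral conditions; no stereocentre is formed and the acetal carbon is not exposed to base.

Step 4
Reactants: 5 (5S)-4-ethyl-3-methyl-5-[(1R,2S,5R)-menthyloxy]furan-2(5H)-one; 6 (E)-1-methoxy-3-(trimethylsilyloxy)buta-1,3-diene
Product: 8 (3S,3aS,7aR)-3a-ethyl-7a-methyl-3-[(1R,2S,5R)-menthyloxy]-3a,4-dihydro-2-benzofuran-1,5(3H,7aH)-dione (cis-fused enone lactone acetal; C7 ketone and C7a=C3a alkene in target locants), via silyl enol ether cycloadduct 7 (not isolated)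
Conditions: 6 (4 equiv), CH2Cl2, 15 kbar, 40 °C; then aq. HCl (0.1 mol/L), THF, 0 °C
Reagents that add atoms: none
Why: Concerted but asynchronous (4+2) cycloaddition (Diels–Alder reaction): the CH2 terminus of 6, which has the largest HOMO coefficient, bonds to the β carbon of the butenolide (the ethyl carbon, future C5) and the methoxy terminus to the α carbon (future C4); the closest known reaction type is the Diels–Alder addition of 5-alkoxy-2(5H)-furanones to 1-alkoxy-3-silyloxydienes. The six-membered carbocycle is closed by intermolecular cycloaddition, both ring bonds (C5–C6 and C4–C3a) forming in the same step, and no other ring is closed. C5 and C4 are created together: their relative configuration (ethyl and methyl cis, cis-fused lactone) follows from suprafacial addition to the ring-locked alkene, and their absolute configuration from the (5S) acetal carbon, because the diene approaches the face anti to the menthyloxy group. The step needs facial selectivity, secured by the acetal substituent next to the reacting β carbon, and regioselectivity, secured by the matched polarisation of the diene and the lactone carbonyl. Endo/exo selectivity is irrelevant, because dilute acid hydrolyses the silyl enol ether of 7 and eliminates methanol to give enone 8. A dienophile substituted at both carbons is at the limit of reactivity, so the strongly negative activation volume is exploited at 15 kbar in place of heat, which would favour diene decomposition and cycloreversion.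

Step 5
Reactants: 8 cis-fused enone lactone acetal
Product: 10 aldol adduct (C3a isopropenyl on the alkyl face; C7a 1-hydroxyethyl on the lactone face; carbinol epimers), via bromomagnesium enolate 9 (not isolated)
Conditions: CH2=C(CH3)MgBr, CuBr·SMe2 (15 mol%), THF, −78 → −40 °C; then CH3CHO, −78 °C; aq. NH4Cl
Reagents that add atoms: isopropenylmagnesium bromide, CC(=C)[Mg]Br; acetaldehyde, CC=O
Why: Copper-catalysed conjugate addition followed by aldol trapping of the regiodefined enolate; the isopropenyl group is expected to enter C3a on the convex alkyl face, anti to the lactone carbonyl on the neighbouring C4. The configurations at C7a and at the carbinol carbon do not matter, since both are erased in step 6.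

Step 6
Reactants: 10 aldol adduct
Product: 12 (E)-ethylidene ketone (C7 ketone; C7a=CH–CH3 with the methyl syn to C3a), via mesylate 11 (not isolated)
Conditions: MsCl, Et3N, CH2Cl2, 0 °C → rt
Reagents that add atoms: none
Why: Mesylation and E1cB elimination through the C7a enolate complete an aldol condensation; the E isomer (methyl turned away from the carbonyl oxygen) is the expected product, and the mild amine base and low temperature are chosen so that the γ proton at C3a is not removed and the alkene does not move into the ring.

Step 7
Reactants: 12 (E)-ethylidene ketone
Product: 14 trans-2,3-disubstituted ketone (C3a isopropenyl on the alkyl face; C7a (R)-but-3-en-2-yl on the lactone face), via bromomagnesium enolate 13 (not isolated)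
Conditions: CH2=CHMgBr, CuBr·SMe2 (15 mol%), THF, −78 → −30 °C; aq. NH4Cl
Reagents that add atoms: vinylmagnesium bromide, C=C[Mg]Br
Why: Copper-catalysed conjugate addition to an exocyclic enone; allylic 1,3-strain with the ethylidene methyl holds the C3a isopropenyl group pseudo-axial, so the vinyl group should add to C1 on the opposite (lactone) face, which gives the C1 configuration of the target. Protonation of enolate 13 sets C7a, which is epimerisable and should settle as the trans-2,3-disubstituted ketone.

Step 8
Reactants: 14 trans-2,3-disubstituted ketone
Product: 15 trans-fused bicyclic ketone (cyclopentene with C2=C3 closed; C7 ketone)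
Conditions: second-generation Grubbs catalyst RuCl2(=CHPh)(PCy3)(H2IMes) (5 mol%), CH2Cl2, 40 °C
Reagents that add atoms: none
Why: Ring-closing metathesis of the vinyl group with the 1,1-disubstituted isopropenyl group forms the trisubstituted cyclopentene with loss of ethene; the two alkenyl groups are trans-diequatorial and within reach, and the neutral conditions do not epimerise C7a.

Step 9
Reactants: 15 trans-fused bicyclic ketone
Product: 17 enol triflate (C6=C7–OTf), via potassium enolate 16 (not isolated)
Conditions: KHMDS, THF, −78 °C; then PhNTf2, −78 → −20 °C
Reagents that add atoms: N-phenylbis(trifluoromethanesulfonimide), O=S(=O)(N(c1ccccc1)S(=O)(=O)C(F)(F)F)C(F)(F)F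
Why: Kinetic deprotonation with a bulky amide at low temperature should take a C6 methylene proton in preference to the fully flanked C7a methine, and O-sulfonylation of the enolate fixes the alkene at C6=C7 while the trans ring fusion is left untouched.

Step 10
Reactants: 17 enol triflate
Product: 18 diene lactone acetal (C6=C7–CH3; complete carbocycle)
Conditions: MeMgBr, Fe(acac)3 (5 mol%), THF/NMP, −30 → 0 °C
Reagents that add atoms: methylmagnesium bromide, C[Mg]Br
Why: Iron-catalysed Kumada-type cross-coupling of an alkenyl triflate, which is faster at low temperature than Grignard addition to the hindered lactone; the alkene position is retained.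

Step 11
Reactants: 18 diene lactone acetal
Product: 19 hydroxy lactone (lactol form of the C5-formyl C4-carboxylic acid; hemiacetal epimers)
Conditions: LiOH·H2O, THF/H2O, 50 °C; then aq. HCl (0.1 mol/L) to pH 3, 0 °C
Reagents that add atoms: lithium hydroxide, [Li+].[OH-]
Why: Saponification of the pseudo-ester: hydroxide opens the lactone and the hemiacetal anion expels menthoxide, giving the formyl carboxylate, which closes to the lactol on mild acidification. The aldehyde sits on a quaternary carbon and cannot enolise, hot acid (which could protonate the trisubstituted alkenes) is avoided, and the auxiliary is recovered.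

Step 12
Reactants: 19 hydroxy lactone; 20 diethyl [(2E)-3-phenylprop-2-en-1-yl]phosphonate (diethyl cinnamylphosphonate)
Product: 22 (1R,3aR,4R,5S,7aS)-5-ethyl-1,3,4,7-tetramethyl-5-[(1E,3E)-4-phenylbuta-1,3-dien-1-yl]-3a,4,5,7a-tetrahydro-1H-indene-4-carboxylic acid, via lithium formyl carboxylate 21 (not isolated)
Conditions: 20 (3 equiv), LiHMDS (3 equiv), THF, −78 °C; add 19, −78 °C → rt; aq. HCl (0.1 mol/L) to pH 3, 0 °C
Reagents that add atoms: none
Why: Horner–Wadsworth–Emmons olefination; the first equivalent of phosphonate anion opens the lactol to the formyl carboxylate 21, and a further equivalent adds to the non-enolisable aldehyde and eliminates phosphate to give the new E alkene, the styryl E geometry being carried in from 20.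

## Compound list

1 | mucobromic acid (3,4-dibromo-5-hydroxyfuran-2(5H)-one) | OC1OC(=O)C(Br)=C1Br | starting material
2 | (−)-menthol, (1R,2S,5R)-2-isopropyl-5-methylcyclohexan-1-ol | C[C@@H]1CC[C@H]([C@@H](C1)O)C(C)C | starting material
3 | (5S)-3,4-dibromo-5-[(1R,2S,5R)-menthyloxy]furan-2(5H)-one | BrC1=C(Br)C(=O)O[C@@H]1O[C@@H]2C[C@H](C)CC[C@H]2C(C)C | intermediate
4 | (5S)-3-bromo-4-ethyl-5-[(1R,2S,5R)-menthyloxy]furan-2(5H)-one | CCC1=C(Br)C(=O)O[C@@H]1O[C@@H]2C[C@H](C)CC[C@H]2C(C)C | intermediate
5 | (5S)-4-ethyl-3-methyl-5-[(1R,2S,5R)-menthyloxy]furan-2(5H)-one | CCC1=C(C)C(=O)O[C@@H]1O[C@@H]2C[C@H](C)CC[C@H]2C(C)C | intermediate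
6 | (E)-1-methoxy-3-(trimethylsilyloxy)buta-1,3-diene | CO/C=C/C(=C)O[Si](C)(C)C | starting material
7 | silyl enol ether cycloadduct (C7 OSiMe3; C7=C7a; C3a OMe of either configuration; cis-fused lactone acetal) | CC[C@]12CC(O[Si](C)(C)C)=CC(OC)[C@@]1(C)C(=O)O[C@@H]2O[C@@H]3C[C@H](C)CC[C@H]3C(C)C | intermediate
8 | (3S,3aS,7aR)-3a-ethyl-7a-methyl-3-[(1R,2S,5R)-menthyloxy]-3a,4-dihydro-2-benzofuran-1,5(3H,7aH)-dione (cis-fused enone lactone acetal) | CC[C@]12CC(=O)C=C[C@@]1(C)C(=O)O[C@@H]2O[C@@H]3C[C@H](C)CC[C@H]3C(C)C | intermediate
9 | bromomagnesium enolate (C7 OMgBr; C7=C7a; C3a isopropenyl on the alkyl face) | CC[C@]12CC(O[Mg]Br)=C[C@H](C(C)=C)[C@@]1(C)C(=O)O[C@@H]2O[C@@H]3C[C@H](C)CC[C@H]3C(C)C | intermediate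
10 | aldol adduct (C3a isopropenyl on the alkyl face; C7a 1-hydroxyethyl on the lactone face; carbinol epimers) | CC[C@]12CC(=O)[C@@H](C(C)O)[C@H](C(C)=C)[C@@]1(C)C(=O)O[C@@H]2O[C@@H]3C[C@H](C)CC[C@H]3C(C)C | intermediate
11 | mesylate of 10 | CC[C@]12CC(=O)[C@@H](C(C)OS(C)(=O)=O)[C@H](C(C)=C)[C@@]1(C)C(=O)O[C@@H]2O[C@@H]3C[C@H](C)CC[C@H]3C(C)C | intermediate
12 | (E)-ethylidene ketone (C7 ketone; C7a=CH–CH3, methyl syn to C3a) | CC[C@]12CC(=O)/C(=C/C)[C@H](C(C)=C)[C@@]1(C)C(=O)O[C@@H]2O[C@@H]3C[C@H](C)CC[C@H]3C(C)C | intermediate
13 | bromomagnesium enolate (C7 OMgBr; C7=C7a; C7a bearing (R)-but-3-en-2-yl) | CC[C@]12CC(O[Mg]Br)=C([C@H](C)C=C)[C@H](C(C)=C)[C@@]1(C)C(=O)O[C@@H]2O[C@@H]3C[C@H](C)CC[C@H]3C(C)C | intermediate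
14 | trans-2,3-disubstituted ketone (C3a isopropenyl on the alkyl face; C7a (R)-but-3-en-2-yl on the lactone face) | CC[C@]12CC(=O)[C@@H]([C@H](C)C=C)[C@H](C(C)=C)[C@@]1(C)C(=O)O[C@@H]2O[C@@H]3C[C@H](C)CC[C@H]3C(C)C | intermediate
15 | trans-fused bicyclic ketone (cyclopentene C2=C3; C7 ketone) | CC[C@]12CC(=O)[C@H]4[C@H](C)C=C(C)[C@@H]4[C@@]1(C)C(=O)O[C@@H]2O[C@@H]3C[C@H](C)CC[C@H]3C(C)C | intermediate
16 | potassium enolate (C6=C7–OK) | CC[C@]12C=C([O-])[C@H]4[C@H](C)C=C(C)[C@@H]4[C@@]1(C)C(=O)O[C@@H]2O[C@@H]3C[C@H](C)CC[C@H]3C(C)C.[K+] | intermediate
17 | enol triflate (C6=C7–OTf) | CC[C@]12C=C(OS(=O)(=O)C(F)(F)F)[C@H]4[C@H](C)C=C(C)[C@@H]4[C@@]1(C)C(=O)O[C@@H]2O[C@@H]3C[C@H](C)CC[C@H]3C(C)C | intermediate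
18 | diene lactone acetal (C6=C7–CH3; complete carbocycle; menthyl pseudo-ester) | CC[C@]12C=C(C)[C@H]4[C@H](C)C=C(C)[C@@H]4[C@@]1(C)C(=O)O[C@@H]2O[C@@H]3C[C@H](C)CC[C@H]3C(C)C | intermediate
19 | hydroxy lactone (lactol form of the C5-formyl C4-carboxylic acid; hemiacetal epimers) | CC[C@]12C=C(C)[C@H]3[C@H](C)C=C(C)[C@@H]3[C@@]1(C)C(=O)OC2O | intermediate
20 | diethyl [(2E)-3-phenylprop-2-en-1-yl]phosphonate | CCOP(=O)(OCC)C/C=C/c1ccccc1 | starting material
21 | lithium formyl carboxylate (ring-opened form of 19) | CC[C@]1(C=O)C=C(C)[C@H]2[C@H](C)C=C(C)[C@@H]2[C@@]1(C)C(=O)[O-].[Li+] | intermediate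
22 | (1R,3aR,4R,5S,7aS)-5-ethyl-1,3,4,7-tetramethyl-5-[(1E,3E)-4-phenylbuta-1,3-dien-1-yl]-3a,4,5,7a-tetrahydro-1H-indene-4-carboxylic acid | CC[C@]1(/C=C/C=C/c2ccccc2)C=C(C)[C@H]2[C@H](C)C=C(C)[C@@H]2[C@@]1(C)C(=O)O | target

## Step count and least certain steps

Total: 12 steps. Longest linear sequence: 12 steps (1 → 22); all other components are commercial.

**Step 4 (key step).** The most likely failure is that no cycloaddition takes place: both dienophile carbons are fully substituted, and decomposition or polymerisation of the diene may outrun the addition even under pressure. The fallback sets out from 4 and returns at 8. It runs the cycloaddition one substituent lighter and puts the angular methyl in afterwards.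
- Hydrodebromination of 4 (Bu3SnH, Pd(PPh3)4) would give (5S)-4-ethyl-5-menthyloxyfuran-2(5H)-one F1, a β-monoalkyl butenolide of an established dienophile class.
- F1 and commercial 2-(trimethylsilyloxy)buta-1,3-diene under pressure would give the cis-fused silyl enol ether cycloadduct F2, with the same orientation (silyloxy carbon joined through CH2 to C5) and the same approach anti to the menthyloxy group.
- Because the ketone is still masked, LDA can remove only the lactone α proton at C4, and MeI should alkylate from the convex face to keep the lactone cis-fused, giving the C4-methylated silyl enol ether F3.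
- Saegusa–Ito dehydrogenation of F3 (Pd(OAc)2, MeCN), whose enol ether double bond already points toward C7a, would give 8.

**Step 5.** The risk is poor or reversed facial selectivity at C3a: both faces of the enone carry a substituent of the neighbouring quaternary carbon, and the preference for the alkyl face rests on the convex shape of the bicycle and on attack anti to the lactone carbonyl. The fallback sets out from 8 and returns at 10. It replaces substrate control by ligand control: a Hayashi–Miyaura addition of isopropenylboronic acid pinacol ester with [Rh(OH)(cod)]2 and the enantiomer of BINAP that directs the alkenyl group to the alkyl face would give the C3a-isopropenyl ketone F4. LDA should then deprotonate F4 at the C7a methylene (C6 is neopentyl), and acetaldehyde would give 10.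

**Step 7.** The risk is low diastereofacial selectivity at the exocyclic carbon. The argument needs the C3a isopropenyl group to stay pseudo-axial, which costs a 1,3-repulsion with the C5 ethyl group, and an E/Z mixture of 12 would erode C1 further. The fallback sets out from 8 and returns at 14. The copper-catalysed isopropenyl addition is run with Me3SiCl to give the trimethylsilyl enol ether F5. Iridium-catalysed branched-selective allylic alkylation of F5 ([Ir(cod)Cl]2, chiral phosphoramidite ligand, (E)-but-2-enyl methyl carbonate, CsF, ZnF2) would then set C1 under catalyst control, while C7a is set by approach anti to the C3a substituent, giving 14.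

**Step 9.** The risk is competing deprotonation at the C7a methine, because the C6 methylene is neopentyl; this would give the regioisomeric triflate and destroy the trans ring fusion. The fallback sets out from 15 and returns at 18. MeMgBr with CeCl3 should add to the C7 ketone by equatorial attack (the axial path is blocked by the axial C5–C1' bond) to give the C7 tertiary alcohol F6, with the hydroxyl axial on the lactone face. The Burgess reagent eliminates syn, and the C7a hydrogen is anti to this hydroxyl, so the alkene can form only toward C6 (giving 18) or toward the methyl group; an exocyclic isomer would have to be separated.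

**Step 12.** The risk is sluggish addition of the bulky phosphonate anion to a neopentyl aldehyde that is held as a lactol and sits next to a carboxylate, or incomplete E selectivity at the new alkene. The fallback sets out from 19 and returns at 22. It moves the disconnection to C2'–C3'.
- Alkylation of the carboxylate (K2CO3, allyl bromide, DMF) traps the open form as the allyl ester aldehyde F7.
- Takai olefination (CrCl2, CHI3, THF) would give the (E)-iodovinyl allyl ester F8.
- Suzuki–Miyaura coupling with (E)-2-phenylvinylboronic acid (Pd(PPh3)4, aq. K3PO4, THF) would give the allyl ester of the target F9.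
- Deallylation (Pd(PPh3)4, morpholine) would give 22.

## Further compounds

F1 | step 4 | (5S)-4-ethyl-5-[(1R,2S,5R)-menthyloxy]furan-2(5H)-one | CCC1=CC(=O)O[C@@H]1O[C@@H]2C[C@H](C)CC[C@H]2C(C)C
F2 | step 4 | cis-fused silyl enol ether cycloadduct without the C4 methyl (C4–H; C7 OSiMe3; C7=C7a) | CC[C@]12CC(O[Si](C)(C)C)=CC[C@H]1C(=O)O[C@@H]2O[C@@H]3C[C@H](C)CC[C@H]3C(C)C
F3 | step 4 | C4-methylated silyl enol ether (C7 OSiMe3; C7=C7a) | CC[C@]12CC(O[Si](C)(C)C)=CC[C@@]1(C)C(=O)O[C@@H]2O[C@@H]3C[C@H](C)CC[C@H]3C(C)C
F4 | step 5 | C3a-isopropenyl ketone (isopropenyl on the alkyl face; C7a unsubstituted) | CC[C@]12CC(=O)C[C@H](C(C)=C)[C@@]1(C)C(=O)O[C@@H]2O[C@@H]3C[C@H](C)CC[C@H]3C(C)C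
F5 | step 7 | trimethylsilyl enol ether of the C3a-isopropenyl ketone (C7 OSiMe3; C7=C7a) | CC[C@]12CC(O[Si](C)(C)C)=C[C@H](C(C)=C)[C@@]1(C)C(=O)O[C@@H]2O[C@@H]3C[C@H](C)CC[C@H]3C(C)C
F6 | step 9 | C7 tertiary alcohol (C7 methyl equatorial; hydroxyl on the lactone face) | CC[C@]12C[C@@](C)(O)[C@H]4[C@H](C)C=C(C)[C@@H]4[C@@]1(C)C(=O)O[C@@H]2O[C@@H]3C[C@H](C)CC[C@H]3C(C)C
F7 | step 12 | allyl ester of the C5-formyl acid | CC[C@]1(C=O)C=C(C)[C@H]2[C@H](C)C=C(C)[C@@H]2[C@@]1(C)C(=O)OCC=C
F8 | step 12 | allyl ester with an (E)-2-iodovinyl group on C5 | CC[C@]1(/C=C/I)C=C(C)[C@H]2[C@H](C)C=C(C)[C@@H]2[C@@]1(C)C(=O)OCC=C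
F9 | step 12 | allyl ester of 22 | CC[C@]1(/C=C/C=C/c2ccccc2)C=C(C)[C@H]2[C@H](C)C=C(C)[C@@H]2[C@@]1(C)C(=O)OCC=C
A1 | alternative 1 | bicyclic cyclopentenone with the cyclohexene in place (methyl ester; silyloxymethyl on C5) | CC[C@]1(CO[Si](C)(C)C(C)(C)C)C=C(C)[C@H]2[C@H](C)C(=O)C(C)=C2[C@@]1(C)C(=O)OC
A2 | alternative 2 | tricyclic lactone with the complete carbocyclic core | CC[C@@]12COC(=O)[C@]1(C)[C@H]3C(C)=C[C@@H](C)[C@@H]3C(C)=C2
A3 | alternative 3 | bicyclic acid with a p-methoxybenzyloxymethyl group on C5 | CC[C@]1(COCc2ccc(OC)cc2)C=C(C)[C@H]2[C@H](C)C=C(C)[C@@H]2[C@@]1(C)C(=O)O
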